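**Plan**

- Retrosynthetic cuts, in order: the C2–O bond and the lactone C18–O19 link (late allylic oxidations of a Δ3-alkene); the C1–C16 bond of the seven-membered ring (reductive Heck); the C9–C20 and C5–C19 bonds of the decalin (backbone rearrangement); the C12–C13 bond (3-furyllithium plus a C12 aldehyde).
- Enabling feature: ring B/A of the target carries an oxygenated carbon (C19) on C5, and H8β, C20α on C9, H10β and C19α on C5 alternate across the two faces. Consecutive suprafacial 1,2-shifts write exactly this pattern onto an ent-labdane whose C4 bears an axial α-CH2O group and whose C3 bears a hydroxyl, and andrographolide is that ent-labdane.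
- Forward: the decalin of andrographolide is kept, and the side chain is cut to the C12 aldehyde and rebuilt as a 2-bromo-3-furyl ketone. Δ8(17) is moved to Δ7 and converted into the 7α,8α-epoxide, which BF3 rearranges to the neo-clerodane 3-ketone.
- The seven-membered ring (C1–C16) is then closed on the Δ1-3-ketone; the butenolide (C18–O–C19) and the C2 hydroxyl come last.
- Stereochemistry: C3, C4, C5, C9 and C10 of andrographolide are the chiral pool; the α-epoxide fixes C7; C8, C9, C10 and C5 arise from antiperiplanar shifts; C1 is set by the β-disposed tether and C2 by axial hydride delivery.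

Key step: step 8

Remark: labdane/clerodane numbering is used (C13–C16 are the furan carbons, C16 being the α-carbon next to C13; C17 on C8, C18 on C4, C19 on C4 (labdane) or C5 (clerodane), C20 on C10 or C9); α is the face of C20, and the SMILES strings are authoritative for configuration.

**Step 1**
Reactants: 1 andrographolide; 2 tert-butyl(chloro)diphenylsilane
Product: 3 19-O-TBDPS-andrographolide
Conditions: TBDPSCl, imidazole, DMF, 0 °C to rt
Reagents that add atoms: tert-butyl(chloro)diphenylsilane (2), CC(C)(C)[Si](Cl)(c1ccccc1)c1ccccc1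
Why: Imidazole-promoted silylation should take the primary 19-hydroxyl well ahead of the secondary 3- and allylic 14-hydroxyls, and a silyl ether is chosen because its oxygen is a poor nucleophile in the later cationic step and it can be removed with fluoride in the presence of the furan.

**Step 2**
Reactants: 3 19-O-TBDPS-andrographolide
Product: 4 3α-hydroxy-19-(TBDPS-oxy)-13,14,15,16-tetranor-ent-labd-8(17)-en-12-al
Conditions: KMnO4, THF–H2O, 0 °C
Reagents that add atoms: potassium permanganate, [K+].[O-][Mn](=O)(=O)=O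
Why: Permanganate oxidative cleavage should attack the electron-poor, conjugated C12=C13 alkylidene-lactone bond faster than the unconjugated exocyclic C8=C17 bond and fragment the glycol to the C12 aldehyde; no stereocentre is affected because C11 is a methylene.

**Step 3**
Reactants: 4 tetranor C12 aldehyde; 5 3-bromofuran
Product: 6 15,16-epoxy-19-(TBDPS-oxy)-ent-labda-8(17),13(16),14-triene-3α,12ξ-diol (3-furyl carbinol, C12 epimers)
Conditions: 5, n-BuLi, THF, −78 °C (Br–Li exchange); then 4, −78 °C (2.3 equiv of the furyllithium)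
Reagents that add atoms: 3-furyllithium, [Li]c1ccoc1 (generated from 5, Brc1ccoc1)
Why: 1,2-Addition of 3-furyllithium, kept at −78 °C where the 3-lithio isomer is stable, should form the C12–C13 bond after one equivalent has been spent on the 3-OH; the C12 carbinol centre forms without control, which is harmless because it is oxidised in step 5.

**Step 4**
Reactants: 6 3-furyl carbinol
Product: 8 16-bromo-15,16-epoxy-19-(TBDPS-oxy)-ent-labda-8(17),13(16),14-triene-3α,12ξ-diol, via O3/O12/C16-trilithio species 7 (not isolated)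
Conditions: n-BuLi (3.3 equiv), THF, −78 to 0 °C; then BrCH2CH2Br, −78 °C
Reagents that add atoms: 1,2-dibromoethane, BrCCBr
Why: In this alkoxide-directed ortho-lithiation the C12 lithium alkoxide and the ring oxygen both direct metalation to the furan α-carbon C16, and 1,2-dibromoethane transfers bromine to the aryllithium, so the halogen sits where the ring will later be closed; an electrophilic brominating agent is avoided because of the C8=C17 bond.

**Step 5**
Reactants: 8 16-bromo furyl carbinol
Product: 9 16-bromo-15,16-epoxy-3α-hydroxy-19-(TBDPS-oxy)-ent-labda-8(17),13(16),14-trien-12-one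
Conditions: activated MnO2, CH2Cl2, rt
Reagents that add atoms: none
Why: MnO2 should oxidise only the furyl (benzylic-type) carbinol and leave the saturated 3α-hydroxyl that terminates the cascade; the resulting 2-bromo-3-acylfuran is too electron-poor to act as a π-nucleophile in the acid steps that follow.

**Step 6**
Reactants: 9 Δ8(17) bromofuryl ketone
Product: 10 16-bromo-15,16-epoxy-3α-hydroxy-19-(TBDPS-oxy)-ent-labda-7,13(16),14-trien-12-one
Conditions: Co(salen-tBu,tBu)Cl (cat.), PhSiH3 (cat.), benzene, rt
Reagents that add atoms: none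
Why: In this cobalt-hydride (MHAT) alkene isomerisation, reversible hydrogen-atom transfer to the exocyclic methylene gives the tertiary C8 radical, which should return a hydrogen from the accessible C7 methylene to give the trisubstituted Δ7 alkene and stop short of the hindered Δ8(9) isomer; radical conditions avoid a C8 cation next to the ketone.

**Step 7**
Reactants: 10 Δ7 alkene
Product: 12 16-bromo-7α,8α:15,16-diepoxy-3α-hydroxy-19-(TBDPS-oxy)-ent-labda-13(16),14-dien-12-one, via 7β-bromo-8α-hydroxy bromohydrin 11 (not isolated)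
Conditions: NBS, THF–H2O, 0 °C; then aq. K2CO3, rt
Reagents that add atoms: water, O
Why: Bromohydrin formation and base closure: the bromonium should form on the β face away from the axial C20 methyl, water should open it at tertiary C8 from the α face (Markovnikov and trans-diaxial), and the 8α-alkoxide then displaces the 7β-bromide, which gives the 7α,8α-epoxide that direct peracid epoxidation (β face) would not.

**Step 8**
Reactants: 12 7α,8α-epoxy ent-labdan-3α-ol
Product: 13 16-bromo-15,16-epoxy-7α-hydroxy-19-(TBDPS-oxy)-neo-cleroda-13(16),14-diene-3,12-dione (4βH, 8βH, 10βH; C17, C18, C19, C20 all α)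
Conditions: BF3·OEt2 (2 equiv), CH2Cl2, −78 to −30 °C; aq. NaHCO3
Reagents that add atoms: none
Why: Proposed new method: BF3 ionises the tertiary C8–O bond of the 7α,8α-epoxide and the charge is passed on by five suprafacial 1,2-shifts, each entering anti to the bond that leaves (H9β to C8, the C20 methyl from C10 to the α face of C9, H5β to C10, the C19 silyloxymethyl from C4 to the α face of C5, H3β to C4), until the hydroxyl-bearing C3 is reached and loses its proton as the ketone; the closest known reaction type is the Lewis-acid, epoxide-initiated backbone rearrangement of steroid and triterpenoid epoxides, together with the acid-mediated hydride and methyl shifts that take labdanes to halimanes and clerodanes. No ring is closed; the new skeletal bonds are C9–C20 and C5–C19. The five stereocentres made or reset (C8, C9, C10, C5, C4) are each controlled by the anti relationship between the arriving group and the departing bond, which the chair–chair ent-labdane guarantees because the C8–O bond, H9, C20, H5, C19 and H3 are axial and alternately α and β, while the epoxide oxygen stays on C7 as the 7α-hydroxyl. The step needs H9 to migrate in preference to H7 (Meinwald path to a 7-ketone) and the relay to outrun proton loss at C9, C10, C5 and C4; the trans-diaxial alignment of H9 with the breaking C8–O bond, a cold non-basic medium and the irreversible carbonyl sink at C3 are what substrate and conditions offer for this. The C12 ketone and the C16 bromine make the furan too electron-poor to trap a cation, and the bulky silyl ether keeps O19 from closing onto C10.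

**Step 9**
Reactants: 13 7α-hydroxy neo-clerodane diketone; 14 acetic anhydride
Product: 15 7α-acetoxy-16-bromo-15,16-epoxy-19-(TBDPS-oxy)-neo-cleroda-13(16),14-diene-3,12-dione
Conditions: Ac2O, DMAP, Et3N, CH2Cl2, rt
Reagents that add atoms: acetic anhydride (14), CC(=O)OC(C)=O
Why: DMAP-catalysed acylation of the only free hydroxyl, the axial 7α-OH, installs the acetate of the target and shields this alcohol from the oxidant of the next step.

**Step 10**
Reactants: 15 7α-acetate
Product: 16 7α-acetoxy-16-bromo-15,16-epoxy-19-(TBDPS-oxy)-neo-cleroda-1,13(16),14-triene-3,12-dione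
Conditions: IBX, DMSO–toluene, 70 °C
Reagents that add atoms: none
Why: IBX dehydrogenation of a ketone should give the Δ1-3-ketone, because only the C3 ketone has a ring β-hydrogen to lose (H1, through the C2 enol), C5 and C9 being quaternary, so the C12 ketone cannot be desaturated.

**Step 11**
Reactants: 16 Δ1-3-ketone with C16–Br
Product: 17 7α-acetoxy-15,16-epoxy-19-(TBDPS-oxy)-1β,16-cyclo-neo-cleroda-13(16),14-diene-3,12-dione (1αH)
Conditions: Pd(OAc)2 (10 mol%), PPh3, HCO2Na, Bu4NCl, DMF, 80 °C
Reagents that add atoms: none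
Why: Intramolecular reductive Heck reaction: oxidative addition at C16–Br, 7-exo carbopalladation of the enone at C1 and formate reduction of the palladium enolate should close the seven-membered ring, and because the C11–C12 tether hangs from the β-equatorial bond at C9, while the α face of C1 lies under the axial C19 and C20 groups, the furan can only be delivered to the β face, setting C1 (C16 β, H1 α).

**Step 12**
Reactants: 17 tetracyclic 3,12-diketone
Product: 18 7α-acetoxy-15,16-epoxy-3α-hydroxy-19-(TBDPS-oxy)-1β,16-cyclo-neo-cleroda-13(16),14-dien-12-one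
Conditions: L-Selectride, THF, −78 °C
Reagents that add atoms: none
Why: This bulky hydride should reduce the non-conjugated C3 ketone and leave the vinylogous-ester-like C12 furyl ketone and the acetate, and equatorial (β-face) attack, enforced by the axial C19 group on the α face, gives the axial 3α-alcohol needed for anti elimination.

**Step 13**
Reactants: 18 3α-alcohol
Product: 19 7α-acetoxy-15,16-epoxy-19-(TBDPS-oxy)-1β,16-cyclo-neo-cleroda-3,13(16),14-trien-12-one
Conditions: POCl3, pyridine, 0 to 50 °C
Reagents that add atoms: none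
Why: In this E2 dehydration through the dichlorophosphate the axial 3α leaving group is antiperiplanar to the axial H4β, and Zaitsev elimination should give the trisubstituted C3=C4 alkene, which removes the C3 and C4 stereocentres without going through a cation.

**Step 14**
Reactants: 19 Δ3-alkene
Product: 20 7α-acetoxy-15,16-epoxy-18-hydroxy-19-(TBDPS-oxy)-1β,16-cyclo-neo-cleroda-3,13(16),14-trien-12-one
Conditions: SeO2 (0.5 equiv), t-BuOOH, CH2Cl2, rt
Reagents that add atoms: tert-butyl hydroperoxide, CC(C)(C)OO (oxygen relayed through SeO2, O=[Se]=O)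
Why: In this SeO2-catalysed allylic hydroxylation (ene reaction, then [2,3]-shift) selenium bonds to the less substituted C3 and the only allylic hydrogens at the more substituted end are those of the C18 methyl (C5 is quaternary), so the primary allylic alcohol should form; room temperature avoids α-oxidation of the C12 ketone.

**Step 15**
Reactants: 20 C18 allylic alcohol
Product: 21 7α-acetoxy-15,16-epoxy-18,19-dihydroxy-1β,16-cyclo-neo-cleroda-3,13(16),14-trien-12-one
Conditions: HF·pyridine, THF–pyridine, 0 °C to rt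
Reagents that add atoms: none
Why: Fluoride cleavage of the silyl ether under mildly acidic conditions should free the C19 hydroxyl without touching the C7 acetate.

**Step 16**
Reactants: 21 18,19-diol
Product: 23 7α-acetoxy-12-oxo-15,16-epoxy-1β,16-cyclo-neo-cleroda-3,13(16),14-trien-18,19-olide, via C18 lactol 22 (not isolated)
Conditions: activated MnO2 (excess), CH2Cl2, rt
Reagents that add atoms: none
Why: MnO2 oxidative lactonisation: only the allylic C18 alcohol is oxidised to the enal, the neighbouring C19 hydroxyl closes the lactol and MnO2 oxidises this allylic lactol further, so the carbonyl should end at C18 and not at C19.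

**Step 17**
Reactants: 23 Δ3-18,19-olide
Product: 24 7α-acetoxy-2,12-dioxo-15,16-epoxy-1β,16-cyclo-neo-cleroda-3,13(16),14-trien-18,19-olide
Conditions: Rh2(cap)4 (1 mol%), t-BuOOH (70% aq.), ClCH2CH2Cl, 40 °C
Reagents that add atoms: tert-butyl hydroperoxide, CC(C)(C)OO
Why: Dirhodium caprolactamate/t-BuOOH allylic oxidation should convert C2, the γ-methylene of the unsaturated lactone, into the ketone, since the only other activated hydrogen, H1α, is tertiary and buried under the axial C19 and C20 groups.

**Step 18**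
Reactants: 24 2-oxo lactone
Product: 25 target, 7α-acetoxy-2α-hydroxy-12-oxo-15,16-epoxy-1β,16-cyclo-neo-cleroda-3,13(16),14-trien-18,19-olide (CNP0182929.1)
Conditions: NaBH4, CeCl3·7H2O, MeOH–CH2Cl2, −78 °C
Reagents that add atoms: none
Why: Luche reduction: the ene-dione-type C2 ketone is far more electrophilic than the C12 furyl ketone and should be reduced 1,2, and axial hydride delivery on the β face gives the equatorial 2α-alcohol, trans to the C1 substituent.

**Compound list**

1 | andrographolide | C[C@@]12CC[C@H]([C@@]([C@H]1CCC(=C)[C@H]2C/C=C/3\[C@@H](COC3=O)O)(C)CO)O | starting material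
2 | tert-butyl(chloro)diphenylsilane | CC(C)(C)[Si](Cl)(c1ccccc1)c1ccccc1 | starting material
3 | 19-O-TBDPS-andrographolide | C[C@@]12CC[C@H]([C@@]([C@H]1CCC(=C)[C@H]2C/C=C/3\[C@@H](COC3=O)O)(C)CO[Si](c4ccccc4)(c4ccccc4)C(C)(C)C)O | intermediate
4 | 3α-hydroxy-19-(TBDPS-oxy)-13,14,15,16-tetranor-ent-labd-8(17)-en-12-al | C[C@@]12CC[C@H]([C@@]([C@H]1CCC(=C)[C@H]2CC=O)(C)CO[Si](c3ccccc3)(c3ccccc3)C(C)(C)C)O | intermediate
5 | 3-bromofuran | Brc1ccoc1 | starting material
6 | 15,16-epoxy-19-(TBDPS-oxy)-ent-labda-8(17),13(16),14-triene-3α,12ξ-diol | C[C@@]12CC[C@H]([C@@]([C@H]1CCC(=C)[C@H]2CC(O)c3ccoc3)(C)CO[Si](c4ccccc4)(c4ccccc4)C(C)(C)C)O | intermediate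
7 | O3,O12,C16-trilithio derivative of 6 | C[C@@]12CC[C@H]([C@@]([C@H]1CCC(=C)[C@H]2CC(O[Li])c3c([Li])occ3)(C)CO[Si](c4ccccc4)(c4ccccc4)C(C)(C)C)O[Li] | intermediate (not isolated)
8 | 16-bromo-15,16-epoxy-19-(TBDPS-oxy)-ent-labda-8(17),13(16),14-triene-3α,12ξ-diol | C[C@@]12CC[C@H]([C@@]([C@H]1CCC(=C)[C@H]2CC(O)c3c(Br)occ3)(C)CO[Si](c4ccccc4)(c4ccccc4)C(C)(C)C)O | intermediate
9 | 16-bromo-15,16-epoxy-3α-hydroxy-19-(TBDPS-oxy)-ent-labda-8(17),13(16),14-trien-12-one | C[C@@]12CC[C@H]([C@@]([C@H]1CCC(=C)[C@H]2CC(=O)c3c(Br)occ3)(C)CO[Si](c4ccccc4)(c4ccccc4)C(C)(C)C)O | intermediate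
10 | 16-bromo-15,16-epoxy-3α-hydroxy-19-(TBDPS-oxy)-ent-labda-7,13(16),14-trien-12-one | C[C@@]12CC[C@H]([C@@]([C@H]1CC=C(C)[C@H]2CC(=O)c3c(Br)occ3)(C)CO[Si](c4ccccc4)(c4ccccc4)C(C)(C)C)O | intermediate
11 | 7β,16-dibromo-15,16-epoxy-3α,8α-dihydroxy-19-(TBDPS-oxy)-ent-labda-13(16),14-dien-12-one (bromohydrin) | C[C@@]12CC[C@H]([C@@]([C@H]1C[C@H](Br)[C@@](C)(O)[C@H]2CC(=O)c3c(Br)occ3)(C)CO[Si](c4ccccc4)(c4ccccc4)C(C)(C)C)O | intermediate (not isolated)
12 | 16-bromo-7α,8α:15,16-diepoxy-3α-hydroxy-19-(TBDPS-oxy)-ent-labda-13(16),14-dien-12-one (key-step precursor) | C[C@@]12CC[C@H]([C@@]([C@H]1C[C@H]3O[C@@]3(C)[C@H]2CC(=O)c3c(Br)occ3)(C)CO[Si](c4ccccc4)(c4ccccc4)C(C)(C)C)O | intermediate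
13 | 16-bromo-15,16-epoxy-7α-hydroxy-19-(TBDPS-oxy)-neo-cleroda-13(16),14-diene-3,12-dione (key-step product) | O[C@@H]1C[C@@]2(CO[Si](c3ccccc3)(c3ccccc3)C(C)(C)C)[C@H](C)C(=O)CC[C@@H]2[C@@](C)(CC(=O)c2c(Br)occ2)[C@@H]1C | intermediate
14 | acetic anhydride | CC(=O)OC(C)=O | starting material
15 | 7α-acetoxy-16-bromo-15,16-epoxy-19-(TBDPS-oxy)-neo-cleroda-13(16),14-diene-3,12-dione | CC(=O)O[C@@H]1C[C@@]2(CO[Si](c3ccccc3)(c3ccccc3)C(C)(C)C)[C@H](C)C(=O)CC[C@@H]2[C@@](C)(CC(=O)c2c(Br)occ2)[C@@H]1C | intermediate
16 | 7α-acetoxy-16-bromo-15,16-epoxy-19-(TBDPS-oxy)-neo-cleroda-1,13(16),14-triene-3,12-dione | CC(=O)O[C@@H]1C[C@@]2(CO[Si](c3ccccc3)(c3ccccc3)C(C)(C)C)[C@H](C)C(=O)C=C[C@@H]2[C@@](C)(CC(=O)c2c(Br)occ2)[C@@H]1C | intermediate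
17 | 7α-acetoxy-15,16-epoxy-19-(TBDPS-oxy)-1β,16-cyclo-neo-cleroda-13(16),14-diene-3,12-dione | CC(=O)O[C@@H]1C[C@@]3(CO[Si](c5ccccc5)(c5ccccc5)C(C)(C)C)[C@H](C)C(=O)C[C@H]2c4occc4C(=O)C[C@@](C)([C@@H]1C)[C@@H]23 | intermediate
18 | 7α-acetoxy-15,16-epoxy-3α-hydroxy-19-(TBDPS-oxy)-1β,16-cyclo-neo-cleroda-13(16),14-dien-12-one | CC(=O)O[C@@H]1C[C@@]3(CO[Si](c5ccccc5)(c5ccccc5)C(C)(C)C)[C@H](C)[C@H](O)C[C@H]2c4occc4C(=O)C[C@@](C)([C@@H]1C)[C@@H]23 | intermediate
19 | 7α-acetoxy-15,16-epoxy-19-(TBDPS-oxy)-1β,16-cyclo-neo-cleroda-3,13(16),14-trien-12-one | CC(=O)O[C@@H]1C[C@@]3(CO[Si](c5ccccc5)(c5ccccc5)C(C)(C)C)C(C)=CC[C@H]2c4occc4C(=O)C[C@@](C)([C@@H]1C)[C@@H]23 | intermediate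
20 | 7α-acetoxy-15,16-epoxy-18-hydroxy-19-(TBDPS-oxy)-1β,16-cyclo-neo-cleroda-3,13(16),14-trien-12-one | CC(=O)O[C@@H]1C[C@@]3(CO[Si](c5ccccc5)(c5ccccc5)C(C)(C)C)C(CO)=CC[C@H]2c4occc4C(=O)C[C@@](C)([C@@H]1C)[C@@H]23 | intermediate
21 | 7α-acetoxy-15,16-epoxy-18,19-dihydroxy-1β,16-cyclo-neo-cleroda-3,13(16),14-trien-12-one | CC(=O)O[C@@H]1C[C@@]3(CO)C(CO)=CC[C@H]2c4occc4C(=O)C[C@@](C)([C@@H]1C)[C@@H]23 | intermediate
22 | 7α-acetoxy-18ξ-hydroxy-18,19:15,16-diepoxy-1β,16-cyclo-neo-cleroda-3,13(16),14-trien-12-one (lactol) | CC(=O)O[C@@H]1C[C@@]23COC(O)C2=CC[C@H]2c4occc4C(=O)C[C@@](C)([C@@H]1C)[C@@H]23 | intermediate (not isolated)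
23 | 7α-acetoxy-12-oxo-15,16-epoxy-1β,16-cyclo-neo-cleroda-3,13(16),14-trien-18,19-olide | CC(=O)O[C@@H]1C[C@@]23COC(=O)C2=CC[C@H]2c4occc4C(=O)C[C@@](C)([C@@H]1C)[C@@H]23 | intermediate
24 | 7α-acetoxy-2,12-dioxo-15,16-epoxy-1β,16-cyclo-neo-cleroda-3,13(16),14-trien-18,19-olide | CC(=O)O[C@@H]1C[C@@]23COC(=O)C2=CC(=O)[C@H]2c4occc4C(=O)C[C@@](C)([C@@H]1C)[C@@H]23 | intermediate
25 | 7α-acetoxy-2α-hydroxy-12-oxo-15,16-epoxy-1β,16-cyclo-neo-cleroda-3,13(16),14-trien-18,19-olide (CNP0182929.1) | CC(=O)O[C@@H]1C[C@@]23COC(=O)C2=C[C@H](O)[C@H]2c4occc4C(=O)C[C@@](C)([C@@H]1C)[C@@H]23 | target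

**Step count and risks**

Total steps: 18. Longest linear sequence: 18 steps, from andrographolide (3-bromofuran enters at step 3).

Steps most likely to fail:

1. Step 8 (Proposed new method). The shift relay may be cut short by proton loss from the C10 cation, or may never start because H7 shifts to C8 and the epoxide collapses towards a 7-ketone; the silyloxymethyl shift is the slowest link. The fallback splits the rearrangement into two stages, each of a known type, and sets out from epoxide 12. Opening with BF3·OEt2 in a donor solvent (Et2O, 0 °C), where epoxide-triggered backbone shifts of decalins are known to end at the ring-fusion olefin, would give after the hydride and methyl shifts 16-bromo-15,16-epoxy-3α,7α-dihydroxy-19-(TBDPS-oxy)-ent-halima-5(10),13(16),14-trien-12-one F1. F1 would then be re-ionised with a strong Brønsted acid (TfOH, CH2Cl2–HFIP, −40 °C): protonation of the tetrasubstituted olefin at C10 from the β face (C20 blocks the α face) gives the C5 cation, and a Wagner–Meerwein/pinacol-type finish (C19 shift, H3 shift) comes back to the route at ketone 13.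

2. Step 11. Formate reduction of the arylpalladium species (hydrodebromination) may outrun the slow 7-exo insertion into the hindered enone. The fallback replaces the organopalladium pathway with a radical one and sets out from bromide 16: Bu3SnH added slowly with AIBN in benzene at 80 °C would generate the C16 furyl σ-radical, which adds 7-exo to C1 of the enone on the tether-accessible β face, and the α-keto radical is reduced by the stannane, returning directly at ketone 17. This fallback makes no compound outside the list (F0).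

3. Step 17. Hydrogen abstraction at the electron-poor γ-position of the lactone may be sluggish or unselective against the furan-activated H1. The fallback moves the ring oxidation forward to the electron-rich alkene 19, where allylic oxidation of a simple trisubstituted cyclohexene is standard. From 19, CrO3·3,5-dimethylpyrazole (CH2Cl2, −20 °C) would give 7α-acetoxy-15,16-epoxy-19-(TBDPS-oxy)-1β,16-cyclo-neo-cleroda-3,13(16),14-triene-2,12-dione F2. SeO2 in dioxane at 80 °C would then oxidise the γ-methyl of this enone to the 18-hydroxy enone F3, HF·pyridine would give the 18,19-diol F4, and MnO2 would close the lactone through the lactol F5, coming back to the route at 24.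

**Further compounds**

F1 | step 8 | 16-bromo-15,16-epoxy-3α,7α-dihydroxy-19-(TBDPS-oxy)-ent-halima-5(10),13(16),14-trien-12-one | O[C@@H]1CC2=C(CC[C@@H](O)[C@@]2(C)CO[Si](c3ccccc3)(c3ccccc3)C(C)(C)C)[C@@](C)(CC(=O)c3c(Br)occ3)[C@@H]1C
F0 | step 11 | none | none
F2 | step 17 | 7α-acetoxy-15,16-epoxy-19-(TBDPS-oxy)-1β,16-cyclo-neo-cleroda-3,13(16),14-triene-2,12-dione | CC(=O)O[C@@H]1C[C@@]3(CO[Si](c5ccccc5)(c5ccccc5)C(C)(C)C)C(C)=CC(=O)[C@H]2c4occc4C(=O)C[C@@](C)([C@@H]1C)[C@@H]23
F3 | step 17 | 7α-acetoxy-15,16-epoxy-18-hydroxy-19-(TBDPS-oxy)-1β,16-cyclo-neo-cleroda-3,13(16),14-triene-2,12-dione | CC(=O)O[C@@H]1C[C@@]3(CO[Si](c5ccccc5)(c5ccccc5)C(C)(C)C)C(CO)=CC(=O)[C@H]2c4occc4C(=O)C[C@@](C)([C@@H]1C)[C@@H]23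
F4 | step 17 | 7α-acetoxy-15,16-epoxy-18,19-dihydroxy-1β,16-cyclo-neo-cleroda-3,13(16),14-triene-2,12-dione | CC(=O)O[C@@H]1C[C@@]3(CO)C(CO)=CC(=O)[C@H]2c4occc4C(=O)C[C@@](C)([C@@H]1C)[C@@H]23
F5 | step 17 | 7α-acetoxy-18ξ-hydroxy-18,19:15,16-diepoxy-1β,16-cyclo-neo-cleroda-3,13(16),14-triene-2,12-dione (lactol) | CC(=O)O[C@@H]1C[C@@]23COC(O)C2=CC(=O)[C@H]2c4occc4C(=O)C[C@@](C)([C@@H]1C)[C@@H]23
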